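**Retrosynthetic overview**
- The 7-OH is unmasked last from a 7-O-tert-butyl ether. The 8-isovalerate comes from chemoselective acylation of a 5,8-hydroquinone, where 5-OH is chelated to C4=O and 8-OH is free.
- Key step: the whole A-ring is removed by a Moore–Liebeskind ring expansion (4π opening, then 6π closure) of a 4-(γ-pyranonyl)-4-hydroxycyclobutenone. No acetophenone, chalcone, Baker–Venkataraman or Allan–Robinson chemistry is used.
- The cyclobutenone comes from a 5-magnesiated 2-aryl-3-methoxy-γ-pyrone and the mixed squarate 3-tert-butoxy-4-methoxycyclobutenedione. The squarate carries C5–C8 with all four oxygens already differentiated.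
- The γ-pyrone comes from pyromeconic acid by C2 iodination, O-methylation, Suzuki coupling and C5 iodination. The mixed squarate comes from dimethyl squarate.
- Ring order: the C-ring is purchased, the B-ring is attached by Suzuki coupling, and the A-ring is formed last by benzannulation.

Assumption: the target SMILES has no stereocentre and no stereogenic double bond, so "single enantiomer" does not apply. The only stereocentre in the route (in 10) is racemic and is destroyed in Step 8.

**Step 1**
Reactants: 1, 3-hydroxy-4H-pyran-4-one (pyromeconic acid)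
Product: 2, 3-hydroxy-2-iodo-4H-pyran-4-one
Conditions: I2, KI, Na2CO3, H2O, 0 °C → rt; then HCl to pH 2
Reagents that add atoms: iodine, II
Why: Phenol-type electrophilic iodination of the pyromeconate anion occurs only at C2, the enolic carbon ortho to the 3-oxygen, which is the same site at which pyromeconic and kojic acids undergo halogenation, Mannich and hydroxymethylation reactions.

**Step 2**
Reactants: 2, 3-hydroxy-2-iodo-4H-pyran-4-one
Product: 3, 2-iodo-3-methoxy-4H-pyran-4-one
Conditions: MeI, K2CO3, acetone, 40 °C
Reagents that add atoms: iodomethane, CI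
Why: Williamson O-methylation of the acidic enol (pKa about 8) needs only a mild heterogeneous base, which leaves the vinylogous acyl iodide untouched.

**Step 3**
Reactants: 3, 2-iodo-3-methoxy-4H-pyran-4-one; 4, 4-methoxyphenylboronic acid
Product: 5, 3-methoxy-2-(4-methoxyphenyl)-4H-pyran-4-one
Conditions: Pd(dppf)Cl2 (3 mol %), K3PO4, 1,4-dioxane/H2O 10:1, 70 °C
Reagents that add atoms: 4-methoxyphenylboronic acid (4), COc1ccc(B(O)O)cc1
Why: In this Suzuki–Miyaura coupling the C2–I bond sits on the β-carbon of the enone, so oxidative addition is fast and the pyranone tolerates the mild phosphate base.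

**Step 4**
Reactants: 5, 3-methoxy-2-(4-methoxyphenyl)-4H-pyran-4-one
Product: 6, 5-iodo-3-methoxy-2-(4-methoxyphenyl)-4H-pyran-4-one
Conditions: I2, CAN, MeCN, 65 °C
Reagents that add atoms: iodine, II
Why: Electrophilic α-iodination, as used for 3-iodination of chromones and methoxyflavones, attacks C5 because it is the only free enol-ether β-carbon (O1–C6=C5), while C6 is electrophilic and the anisyl ring is deactivated by conjugation with the pyranone.

**Step 5**
Reactants: 7, 3,4-dimethoxycyclobut-3-ene-1,2-dione (dimethyl squarate)
Product: 8, 3-hydroxy-4-methoxycyclobut-3-ene-1,2-dione (monomethyl squarate)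
Conditions: NaOH (1.0 equiv), MeOH/H2O, 0 °C; Amberlite IR-120 (H+), evaporate
Reagents that add atoms: sodium hydroxide, [Na+].[OH-]
Why: Vinylogous ester saponification by addition–elimination stops cleanly at the monoester because the resulting squarate monoanion resists a second attack.

**Step 6**
Reactants: 8, 3-hydroxy-4-methoxycyclobut-3-ene-1,2-dione
Product: 9, 3-tert-butoxy-4-methoxycyclobut-3-ene-1,2-dione
Conditions: t-BuOC(=NH)CCl3 (1.5 equiv), CH2Cl2/cyclohexane, rt, no added acid
Reagents that add atoms: tert-butyl 2,2,2-trichloroacetimidate, CC(C)(C)OC(=N)C(Cl)(Cl)Cl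
Why: In this imidate O-tert-butylation the strong vinylogous acid (pKa about 1) protonates the imidate itself and captures the tert-butyl cation on oxygen, giving a stable ester of the same type as the isolable di-tert-butyl squarate.

**Step 7**
Reactants: 6, 5-iodo-3-methoxy-2-(4-methoxyphenyl)-4H-pyran-4-one; 9, 3-tert-butoxy-4-methoxycyclobut-3-ene-1,2-dione
Product: 10, (±)-2-tert-butoxy-4-hydroxy-3-methoxy-4-[5-methoxy-6-(4-methoxyphenyl)-4-oxo-4H-pyran-3-yl]cyclobut-2-en-1-one
Conditions: 6, i-PrMgCl·LiCl (1.05 equiv), THF, −78 → −40 °C, 20 min; cannulate into 9 (1.2 equiv), THF, −78 °C; aq NH4Cl at −78 °C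
Reagents that add atoms: none beyond reactants 6 and 9
Why: Knochel-type I/Mg exchange (closest analogues are 5-magnesiated 1,3-dioxin-4-ones and uracils) followed by the standard 1,2-addition to a squarate should favour the carbonyl next to C–OMe, because the neighbouring tert-butoxy group shields the other carbonyl and its twisted oxygen donates less to the one attacked; the new carbinol stereocentre is racemic and is erased in Step 8.

**Step 8 (key step)**
Reactants: 10, the 4-hydroxycyclobutenone from Step 7
Product: 11, 7-tert-butoxy-5,8-dihydroxy-3,6-dimethoxy-2-(4-methoxyphenyl)-4H-chromen-4-one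
Conditions: degassed toluene (0.02 M), 110 °C, 1–2 h, Ar; concentrate and carry forward crude under Ar
Reagents that add atoms: none
Why: In the Moore–Liebeskind rearrangement, conrotatory 4π opening turns OH outward and the pyranonyl group inward, and the resulting dienylketene undergoes 6π closure onto pyranone C6 and tautomerises, so carbinol C becomes C5-OH, C(OMe) becomes C6, C(Ot-Bu) becomes C7 and the ketene carbon becomes C8-OH bonded to C8a.

**Step 9**
Reactants: 11, the 5,8-hydroquinone from Step 8; 12, 3-methylbutanoyl chloride (isovaleryl chloride)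
Product: 13, 7-tert-butoxy-5-hydroxy-3,6-dimethoxy-2-(4-methoxyphenyl)-4-oxo-4H-chromen-8-yl 3-methylbutanoate
Conditions: 12 (1.05 equiv), Et3N, DMAP (5 mol %), degassed CH2Cl2, −20 → 0 °C, Ar
Reagents that add atoms: isovaleryl chloride (12), CC(C)CC(=O)Cl
Why: Chemoselective O-acylation takes the free 8-OH because the 5-OH is locked in the six-membered hydrogen-bond chelate with C4=O and acylates far more slowly, and 7-O is blocked as the tert-butyl ether.

**Step 10**
Reactants: 13, the 7-O-tert-butyl 8-isovalerate from Step 9
Product: 14, 5,7-dihydroxy-3,6-dimethoxy-2-(4-methoxyphenyl)-4-oxo-4H-chromen-8-yl 3-methylbutanoate (target)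
Conditions: TFA/CH2Cl2 1:4, 1,3-dimethoxybenzene (scavenger), 0 °C, 30 min
Reagents that add atoms: none
Why: SN1/E1 acidolysis removes the aryl tert-butyl ether while the methyl ethers, the ester and the flavone survive, and 8→7 acyl migration is disfavoured because 7-OH is the most acidic (vinylogous acid) hydroxyl, which makes the 8-ester the thermodynamic isomer.

**Compound list**
1 | 3-hydroxy-4H-pyran-4-one (pyromeconic acid) | O=c1ccocc1O | starting material
2 | 3-hydroxy-2-iodo-4H-pyran-4-one | O=c1ccoc(I)c1O | intermediate
3 | 2-iodo-3-methoxy-4H-pyran-4-one | COc1c(I)occc1=O | intermediate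
4 | 4-methoxyphenylboronic acid | COc1ccc(B(O)O)cc1 | starting material
5 | 3-methoxy-2-(4-methoxyphenyl)-4H-pyran-4-one | COc1ccc(-c2occc(=O)c2OC)cc1 | intermediate
6 | 5-iodo-3-methoxy-2-(4-methoxyphenyl)-4H-pyran-4-one | COc1ccc(-c2occ(I)c(=O)c2OC)cc1 | intermediate
7 | 3,4-dimethoxycyclobut-3-ene-1,2-dione (dimethyl squarate) | COC1=C(OC)C(=O)C1=O | starting material
8 | 3-hydroxy-4-methoxycyclobut-3-ene-1,2-dione | COC1=C(O)C(=O)C1=O | intermediate
9 | 3-tert-butoxy-4-methoxycyclobut-3-ene-1,2-dione | COC1=C(OC(C)(C)C)C(=O)C1=O | intermediate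
10 | (±)-2-tert-butoxy-4-hydroxy-3-methoxy-4-[5-methoxy-6-(4-methoxyphenyl)-4-oxo-4H-pyran-3-yl]cyclobut-2-en-1-one (racemic) | COc1ccc(-c2occ(C3(O)C(OC)=C(OC(C)(C)C)C3=O)c(=O)c2OC)cc1 | intermediate
11 | 7-tert-butoxy-5,8-dihydroxy-3,6-dimethoxy-2-(4-methoxyphenyl)-4H-chromen-4-one | COc1ccc(-c2oc3c(O)c(OC(C)(C)C)c(OC)c(O)c3c(=O)c2OC)cc1 | intermediate
12 | 3-methylbutanoyl chloride (isovaleryl chloride) | CC(C)CC(=O)Cl | starting material
13 | 7-tert-butoxy-5-hydroxy-3,6-dimethoxy-2-(4-methoxyphenyl)-4-oxo-4H-chromen-8-yl 3-methylbutanoate | COc1ccc(-c2oc3c(OC(=O)CC(C)C)c(OC(C)(C)C)c(OC)c(O)c3c(=O)c2OC)cc1 | intermediate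
14 | 5,7,8-trihydroxy-3,6,4'-trimethoxyflavone 8-isovalerate (achiral) | COc1ccc(-c2oc3c(OC(=O)CC(C)C)c(O)c(OC)c(O)c3c(=O)c2OC)cc1 | target

**Total step count:** 10
**Longest linear sequence:** 8 (Steps 1–4, then 7–10). Steps 5–6 form the convergent two-step branch.

**Three steps most likely to fail**
1. **Step 7.**
   - Risk: The 5-magnesio-pyranone has Mg anti to the ring oxygen and may ring-open by β-elimination to an ynone. i-PrMgCl may add at C6. The Me/t-Bu steric bias on 9 may give only modest regioselectivity.
   - Fallback: Use a carbanion-free, regiochemically blocked coupling. Convert 6 to its pinacol boronate by Miyaura borylation. Add it under Rh(I) catalysis (1,2-addition) to the squarate monoketal 3-tert-butoxy-2,4,4-trimethoxycyclobut-2-en-1-one, whose only C=O sits next to C–OMe. Mild ketal hydrolysis then gives 10.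
2. **Step 8.**
   - Risk: Isobutene may be lost at 110 °C, and the hydroquinone may air-oxidise. A γ-pyrone C=C is an untested 2π partner for this rearrangement.
   - Fallback: Drop the t-Bu differentiation. Take the crude material through the 5,8-quinone (Ag2O, purify, then Na2S2O4) to the 5,7,8-triol and form the 7,8-di-isovalerate. Then cleave only the 7-ester with PhSH/imidazole, the known 7-selective deacylation of flavone esters.
3. **Step 4.**
   - Risk: Iodination may compete on the anisyl ring, or C5 may react sluggishly.
   - Fallback: Change the order of events. Iodinate C5 on arene-free 3 to give 2,5-diiodo-3-methoxy-4H-pyran-4-one. Then run a site-selective Suzuki coupling at the more electrophilic β-carbon C2–I, which gives 6 directly.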